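**Retrosynthetic overview**
1. The 1,4-diketone is unmasked last, by hydrolysis of a 2-methyl-5-alkylfuran.
2. The C3–C1' bond and the single (S) stereocentre come from one new step: an enantioconvergent nickel-catalysed sp3–sp3 Negishi coupling of a racemic 3-bromo-5,7-dimethoxyphthalide with a primary alkylzinc bromide.
3. The bromophthalide comes from 5,7-dimethoxyphthalide by radical bromination; the phthalide comes from 3,5-dimethoxybenzyl alcohol by ring bromination and carbonylative lactonisation.
4. The alkylzinc comes from 2-methylfuran and 1,11-dibromoundecane by lithiation/alkylation and zinc insertion.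
5. Ring order: the benzene and furan rings are bought, the lactone ring is closed in step 2 before the stereocentre is set, and the furan ring is opened in the last step.

In step 6 whichever enantiomer of the pybox ligand gives the (S)-phthalide is used; the first run shows the sense of induction.

**Route**

Step 1
Reactants: 1 3,5-dimethoxybenzyl alcohol
Product: 2 (2-bromo-3,5-dimethoxyphenyl)methanol
Conditions: NBS (1.02 equiv), MeCN, 0 °C to rt
Reagents that add atoms: N-bromosuccinimide, O=C1CCC(=O)N1Br
Why: Electrophilic aromatic bromination goes to C2, which is para to one methoxy group and ortho to the other, so the bromine is placed on the carbon that will carry the lactone carbonyl.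

Step 2
Reactants: 2 (2-bromo-3,5-dimethoxyphenyl)methanol
Product: 3 5,7-dimethoxyisobenzofuran-1(3H)-one
Conditions: Pd(OAc)2 (5 mol%), Xantphos (6 mol%), CO (1 atm), K2CO3 (2 equiv), DMF, 100 °C
Reagents that add atoms: carbon monoxide, [C-]#[O+]
Why: Palladium-catalysed carbonylative lactonisation, in which oxidative addition of the aryl bromide to zerovalent palladium, CO insertion and capture of the acylpalladium by the neighbouring benzylic hydroxyl close the five-membered lactone ring.

Step 3
Reactants: 3 5,7-dimethoxyisobenzofuran-1(3H)-one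
Product: 4 racemic 3-bromo-5,7-dimethoxyisobenzofuran-1(3H)-one
Conditions: NBS (1.05 equiv), AIBN (5 mol%), PhCF3, reflux, visible light; succinimide filtered off, concentrated, used at once
Reagents that add atoms: N-bromosuccinimide, O=C1CCC(=O)N1Br
Why: Wohl–Ziegler radical bromination takes the only benzylic C–H position, which is further activated by the ring oxygen, while the non-polar radical conditions hold back ionic bromination of the arene; the bromide is racemic by design.

Step 4
Reactants: 5 2-methylfuran; 6 1,11-dibromoundecane
Product: 8 2-(11-bromoundecyl)-5-methylfuran, via 5-methyl-2-furyllithium 7 (not isolated)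
Conditions: n-BuLi (1.05 equiv), THF, −78 to 0 °C; then cannulated into 6 (3 equiv), THF, −78 °C to rt; silica chromatography, excess 6 recovered
Reagents that add atoms: none
Why: Lithiation of 2-methylfuran at its free α-position followed by SN2 alkylation of the furyllithium with a primary bromide, with the dibromide in threefold excess so that only one end reacts.

Step 5
Reactants: 8 2-(11-bromoundecyl)-5-methylfuran
Product: 9 [11-(5-methylfuran-2-yl)undecyl]zinc bromide as a titrated DMA solution
Conditions: Zn dust (1.5 equiv), iodine (5 mol%), DMA, 70 °C, 12 h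
Reagents that add atoms: zinc, [Zn]
Why: Direct insertion of iodine-activated zinc into the primary C–Br bond in a polar amide solvent gives the alkylzinc bromide, and the furan is inert to it.

Step 6
Reactants: 4 racemic 3-bromo-5,7-dimethoxyisobenzofuran-1(3H)-one; 9 [11-(5-methylfuran-2-yl)undecyl]zinc bromide
Product: 10 (3S)-5,7-dimethoxy-3-[11-(5-methylfuran-2-yl)undecyl]isobenzofuran-1(3H)-one
Conditions: NiBr2·glyme (10 mol%), iPr-Pybox (13 mol%, one enantiomer), 9 (1.6 equiv), DMA/THF (1:1), −20 °C, 4 added over 2 h, then 12 h
Reagents that add atoms: none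
Why: Proposed new method: an enantioconvergent nickel-catalysed C(sp3)–C(sp3) Negishi alkylation of a racemic 3-bromophthalide, in which a monovalent nickel–pybox species abstracts bromine from either enantiomer of 4 to give one planar, benzylic and oxygen-stabilised phthalidyl radical (no β-hydrogen, so no elimination channel), the chiral divalent alkylnickel complex formed by transmetalation from 9 captures this radical, and reductive elimination from trivalent nickel forges the C3–C1' bond on the face set by the ligand to give the (S) centre; the closest known reaction types are the nickel/pybox enantioconvergent Negishi alkylations of racemic 1-haloindanes and other secondary benzylic bromides and of racemic α-acyloxyalkyl halides with primary alkylzinc reagents, here carried over to a cyclic benzylic pseudo-acyl bromide.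

Step 7
Reactants: 10 (3S)-5,7-dimethoxy-3-[11-(5-methylfuran-2-yl)undecyl]isobenzofuran-1(3H)-one
Product: 11 CJ-13,103 [(3S)-3-(12,15-dioxohexadecyl)-5,7-dimethoxyisobenzofuran-1(3H)-one]
Conditions: AcOH/H2O (3:1), H2SO4 (cat.), 100 °C
Reagents that add atoms: water, O
Why: Acid-catalysed hydrolytic opening of a 2,5-dialkylfuran (reverse Paal–Knorr reaction) unmasks the 1,4-diketone, while the lactone, the aryl methyl ethers and the C3 stereocentre, whose C–O bond is not ionised because both methoxy groups are meta to it, are left unchanged.

**Compound list**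
1 | 3,5-dimethoxybenzyl alcohol | COc1cc(CO)cc(OC)c1 | starting material
2 | (2-bromo-3,5-dimethoxyphenyl)methanol | COc1cc(CO)c(Br)c(OC)c1 | intermediate
3 | 5,7-dimethoxyisobenzofuran-1(3H)-one (5,7-dimethoxyphthalide) | COc1cc(OC)c2c(c1)COC2=O | intermediate
4 | racemic 3-bromo-5,7-dimethoxyisobenzofuran-1(3H)-one | COc1cc(OC)c2c(c1)C(Br)OC2=O | intermediate
5 | 2-methylfuran | Cc1ccco1 | starting material
6 | 1,11-dibromoundecane | BrCCCCCCCCCCCBr | starting material
7 | 5-methyl-2-furyllithium | [Li]c1ccc(C)o1 | intermediate
8 | 2-(11-bromoundecyl)-5-methylfuran | Cc1ccc(CCCCCCCCCCCBr)o1 | intermediate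
9 | [11-(5-methylfuran-2-yl)undecyl]zinc bromide | Cc1ccc(CCCCCCCCCCC[Zn]Br)o1 | intermediate
10 | (3S)-5,7-dimethoxy-3-[11-(5-methylfuran-2-yl)undecyl]isobenzofuran-1(3H)-one | COc1cc(OC)c2c(c1)[C@H](CCCCCCCCCCCc3ccc(C)o3)OC2=O | intermediate
11 | CJ-13,103, (3S)-3-(12,15-dioxohexadecyl)-5,7-dimethoxyisobenzofuran-1(3H)-one | COc1cc(OC)c2c(c1)[C@H](CCCCCCCCCCCC(=O)CCC(C)=O)OC2=O | target

**Totals**
Total step count: 7. Longest linear sequence: 5 steps (steps 1, 2, 3, 6, 7).

**Three steps most likely to fail**

Step 6 (the proposed new coupling). Risks are a racemic background alkylation through ZnBr2-assisted ionisation of 4, homocoupling of the phthalidyl radical, and low enantioselectivity; the ee is read by chiral HPLC on the first run. The fallback uses known chemistry, sets out from alkylzinc 9 and comes back at 10. Commercial 3,5-dimethoxybenzoic acid is brominated at C2 (NBS, MeCN, rt) to 2-bromo-3,5-dimethoxybenzoic acid F1, which SOCl2 (cat. DMF, toluene, 70 °C) turns into 2-bromo-3,5-dimethoxybenzoyl chloride F2. Acylation of 9 with F2 under Pd(PPh3)4 (3 mol%, THF/DMA, 0 °C to rt; Negishi ketone synthesis) gives 1-(2-bromo-3,5-dimethoxyphenyl)-12-(5-methylfuran-2-yl)dodecan-1-one F3. Reduction with BH3·SMe2 and (R)-2-methyl-CBS-oxazaborolidine (20 mol%, THF, −20 °C; aryl as the large group, so the (R) catalyst gives the (S) carbinol) gives (1S)-1-(2-bromo-3,5-dimethoxyphenyl)-12-(5-methylfuran-2-yl)dodecan-1-ol F4. The carbonylative lactonisation of step 2 (Pd(OAc)2, Xantphos, CO, K2CO3, DMF, 100 °C) then closes F4 to 10 without touching the stereocentre.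

Step 3 (radical bromination of an electron-rich phthalide). Risks are nuclear bromination at C4 or C6 and hydrolysis of the moisture-sensitive bromide. The fallback replaces the radical step by an ionic substitution of a lactol; it sets out from 2 and comes back at 4. MnO2 (CH2Cl2, rt) oxidises 2 to 2-bromo-3,5-dimethoxybenzaldehyde F5. Palladium-catalysed hydroxycarbonylation (Pd(OAc)2, Xantphos, CO 1 atm, K2CO3, dioxane/H2O, 90 °C, then acidification) gives racemic 3-hydroxy-5,7-dimethoxyisobenzofuran-1(3H)-one F6, the ring tautomer of the formyl acid. Acetyl bromide (CH2Cl2, 0 °C to rt) converts F6 into 4.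

Step 7 (furan hydrolysis). Risks are incomplete opening, because the reaction is the reverse of a furan-forming equilibrium, and acid-induced aldol cyclisation of the diketone on long heating. The fallback opens the furan oxidatively and then reduces; it sets out from 10 and comes back at 11. mCPBA (1.05 equiv, CH2Cl2, 0 °C) gives (3S)-3-[(13Z)-12,15-dioxohexadec-13-en-1-yl]-5,7-dimethoxyisobenzofuran-1(3H)-one F7, and Zn dust in AcOH (rt) reduces the conjugated C=C to give 11.

**Further compounds**
F1 | step 6 | 2-bromo-3,5-dimethoxybenzoic acid | COc1cc(OC)c(Br)c(c1)C(=O)O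
F2 | step 6 | 2-bromo-3,5-dimethoxybenzoyl chloride | COc1cc(OC)c(Br)c(c1)C(Cl)=O
F3 | step 6 | 1-(2-bromo-3,5-dimethoxyphenyl)-12-(5-methylfuran-2-yl)dodecan-1-one | COc1cc(OC)c(Br)c(c1)C(=O)CCCCCCCCCCCc2ccc(C)o2
F4 | step 6 | (1S)-1-(2-bromo-3,5-dimethoxyphenyl)-12-(5-methylfuran-2-yl)dodecan-1-ol | COc1cc(OC)c(Br)c(c1)[C@@H](O)CCCCCCCCCCCc2ccc(C)o2
F5 | step 3 | 2-bromo-3,5-dimethoxybenzaldehyde | COc1cc(OC)c(Br)c(C=O)c1
F6 | step 3 | racemic 3-hydroxy-5,7-dimethoxyisobenzofuran-1(3H)-one | COc1cc(OC)c2c(c1)C(O)OC2=O
F7 | step 7 | (3S)-3-[(13Z)-12,15-dioxohexadec-13-en-1-yl]-5,7-dimethoxyisobenzofuran-1(3H)-one | COc1cc(OC)c2c(c1)[C@H](CCCCCCCCCCCC(=O)/C=C\C(C)=O)OC2=O
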